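**Retrosynthetic overview**

1. Target 21 comes from alcohol 19 by acylation of the homopropargylic OH, and 19 from silyl ether 18.
2. The strategy rests on ring B, the thiophene that carries the CH2O group and is bonded to ring A: its C3' and C4' carry only hydrogen, so the C3'–C4' bond can be made last by contracting 1,4-dithiin 4-oxide 16 with loss of SO.
3. Oxide 16 comes from dithiin 15 by mono-oxidation at the sulfur flanked by the two CH carbons; 15 comes from the 3-thia-1,5-diketone 14 by Lawesson closure.
4. Diketone 14 is assembled from thioacetate 8 (from ring A chloromethyl ketone 7) and chloride 12 (from 1,3-dichloroacetone and isovaleric acid).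
5. Ketone 7 comes from 3 (Sonogashira coupling of 2-iodothiophene) by C5 lithiation and Weinreb chloroacetylation. Ring order: ring A is bought, the six-membered dithiin is closed next, and ring B is formed from it by contraction.

Key step: step 8

Remark: the target has no stereocentre; sulfoxide 16 is formed and used as the racemate at sulfur, and that centre disappears in step 8. Compounds 2, 4 and 20 are taken as purchased.

**Step 1**
Reactants: 1 2-iodothiophene; 2 tert-butyl(but-3-yn-1-yloxy)dimethylsilane
Product: 3 tert-butyldimethyl{[4-(thiophen-2-yl)but-3-yn-1-yl]oxy}silane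
Conditions: Pd(PPh3)2Cl2 (2 mol%), CuI (4 mol%), Et3N, THF, rt
Reagents that add atoms: none
Why: Sonogashira coupling of a heteroaryl iodide with a terminal alkyne should run at room temperature, and the silyl ether is inert to it.

**Step 2**
Reactants: 3 tert-butyldimethyl{[4-(thiophen-2-yl)but-3-yn-1-yl]oxy}silane; 4 2-chloro-N-methoxy-N-methylacetamide
Product: 7 2-chloro-1-{5-[4-(tert-butyldimethylsilyloxy)but-1-yn-1-yl]thiophen-2-yl}ethan-1-one, via aryllithium 5 (not isolated), via tetrahedral lithium adduct 6 (not isolated)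
Conditions: n-BuLi (1.05 equiv), THF, −78 °C; then 4 (1.2 equiv), −78 → −20 °C; aq NH4Cl
Reagents that add atoms: none
Why: H5 is the only ring proton alpha to sulfur in 3, so alpha-lithiation followed by Weinreb ketone synthesis should give the chloromethyl ketone, the chelated adduct 6 preventing a second addition.

**Step 3**
Reactants: 7 2-chloro-1-{5-[4-(tert-butyldimethylsilyloxy)but-1-yn-1-yl]thiophen-2-yl}ethan-1-one
Product: 8 S-(2-{5-[4-(tert-butyldimethylsilyloxy)but-1-yn-1-yl]thiophen-2-yl}-2-oxoethyl) ethanethioate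
Conditions: KSAc (1.1 equiv), acetone, 0 °C → rt
Reagents that add atoms: potassium thioacetate, CC(=O)[S-].[K+]
Why: SN2 displacement of an alpha-chloro ketone by thioacetate is fast and stores the sulfur as a thioester that cannot dimerise or oxidise to disulfide.

**Step 4**
Reactants: 9 1,3-dichloroacetone; 10 isovaleric acid
Product: 12 3-chloro-2-oxopropyl 3-methylbutanoate, via potassium 3-methylbutanoate 11 (not isolated)
Conditions: 10, KHCO3 (1.0 equiv), DMF, rt; then added slowly to 9 (3 equiv), DMF, 0 °C → rt; excess 9 removed by distillation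
Reagents that add atoms: none
Why: Carboxylate SN2 alkylation by the carbonyl-activated chloride, held at mono-substitution by the excess of dichloroacetone and slow addition of the salt.

**Step 5**
Reactants: 8 S-(2-{5-[4-(tert-butyldimethylsilyloxy)but-1-yn-1-yl]thiophen-2-yl}-2-oxoethyl) ethanethioate; 12 3-chloro-2-oxopropyl 3-methylbutanoate
Product: 14 3-[(2-{5-[4-(tert-butyldimethylsilyloxy)but-1-yn-1-yl]thiophen-2-yl}-2-oxoethyl)sulfanyl]-2-oxopropyl 3-methylbutanoate, via sodium thiolate 13 (not isolated)
Conditions: NaOMe (1.0 equiv), MeOH/THF, −20 °C, degassed; then 12 (1.05 equiv), −20 → 0 °C; AcOH quench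
Reagents that add atoms: none
Why: S-deacetylation by one equivalent of methoxide leaves only the weakly basic thiolate, whose SN2 thioether formation with the alpha-chloro ketone should outrun any transesterification of the ketol ester.

**Step 6**
Reactants: 14 3-[(2-{5-[4-(tert-butyldimethylsilyloxy)but-1-yn-1-yl]thiophen-2-yl}-2-oxoethyl)sulfanyl]-2-oxopropyl 3-methylbutanoate
Product: 15 (6-{5-[4-(tert-butyldimethylsilyloxy)but-1-yn-1-yl]thiophen-2-yl}-1,4-dithiin-2-yl)methyl 3-methylbutanoate
Conditions: Lawesson's reagent (1.2 equiv), toluene, 80 °C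
Reagents that add atoms: Lawesson's reagent, COc1ccc(cc1)P1(=S)SP(=S)(S1)c1ccc(OC)cc1
Why: Lawesson thionation of both ketones of a bis(2-oxoalkyl) sulfide and cyclocondensation with loss of H2S should close the 1,4-dithiin, the new sulfur joining the two former carbonyl carbons so that the original sulfide sulfur is the one flanked by the two CH carbons.

**Step 7**
Reactants: 15 (6-{5-[4-(tert-butyldimethylsilyloxy)but-1-yn-1-yl]thiophen-2-yl}-1,4-dithiin-2-yl)methyl 3-methylbutanoate
Product: 16 (6-{5-[4-(tert-butyldimethylsilyloxy)but-1-yn-1-yl]thiophen-2-yl}-1,4-dithiin-2-yl)methyl 3-methylbutanoate 4-oxide (racemic at sulfur)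
Conditions: mCPBA (1.0 equiv), NaHCO3, CH2Cl2, −78 → −40 °C
Reagents that add atoms: mCPBA, OOC(=O)c1cccc(Cl)c1
Why: Electrophilic sulfide-to-sulfoxide oxidation by a peracid is expected at S4, which has only CH neighbours, whereas S1 is shielded on both sides by the thienyl- and acyloxymethyl-bearing carbons; the new sulfur stereocentre is not controlled and is lost in step 8.

**Step 8**
Reactants: 16 (6-{5-[4-(tert-butyldimethylsilyloxy)but-1-yn-1-yl]thiophen-2-yl}-1,4-dithiin-2-yl)methyl 3-methylbutanoate 4-oxide
Product: 18 {5'-[4-(tert-butyldimethylsilyloxy)but-1-yn-1-yl]-2,2'-bithiophen-5-yl}methyl 3-methylbutanoate, via thiirane S-oxide 17 (not isolated)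
Conditions: PhMe (0.02 M), 110 °C, N2 sweep
Reagents that add atoms: none
Why: On heating, the boat-shaped dithiin oxide should undergo a thermal six-electron electrocyclization in which the lone pair of the sulfide sulfur S1 and the two C=C bonds combine, bonding C3 to C5 across the sulfinyl sulfur to give the cis-fused thiirane S-oxide 17 (a thienyl-stabilised thiocarbonyl ylide), which then loses SO by cheletropic fragmentation and aromatises. The closest known reaction type is the thermal extrusion of sulfur monoxide from 1,4-dithiin 1-oxides to thiophenes, together with the loss of SO from thiirane S-oxides. Ring B is closed by electrocyclic C–C bond formation within the five-atom C=C–S–C=C array followed by cheletropic extrusion, that is a six-to-five ring contraction at carbon. No stereocentre is formed, and the sulfur centre of 16 and the two transient sp3 carbons of 17 vanish on aromatisation. The step needs the sulfur between the two CH carbons to be the one expelled, and the oxygen placed on it in step 7 secures this, because the sulfinyl group is the better leaving fragment and the retained S1 keeps the thienyl and acyloxymethyl carbons as its neighbours, which become the 2 and 5 positions of ring B. The sulfoxide has no beta C–H for syn-elimination, and the thienyl alkyne, silyl ether and ester should be spectators at this temperature.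

**Step 9**
Reactants: 18 {5'-[4-(tert-butyldimethylsilyloxy)but-1-yn-1-yl]-2,2'-bithiophen-5-yl}methyl 3-methylbutanoate
Product: 19 [5'-(4-hydroxybut-1-yn-1-yl)-2,2'-bithiophen-5-yl]methyl 3-methylbutanoate
Conditions: TBAF (1.5 equiv), AcOH (1.5 equiv), THF, 0 °C → rt
Reagents that add atoms: none
Why: Fluoride-induced desilylation, buffered with acetic acid so that the thienylmethyl ester is not cleaved or transferred by alkoxide.

**Step 10**
Reactants: 19 [5'-(4-hydroxybut-1-yn-1-yl)-2,2'-bithiophen-5-yl]methyl 3-methylbutanoate; 20 3-methylbutanoyl chloride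
Product: 21 4-{5'-[(3-methylbutanoyloxy)methyl]-2,2'-bithiophen-5-yl}but-3-yn-1-yl 3-methylbutanoate (CNP0154475.0)
Conditions: Et3N (1.5 equiv), DMAP (5 mol%), CH2Cl2, 0 °C → rt
Reagents that add atoms: none
Why: DMAP-catalysed acylation of an unhindered primary alcohol by an acid chloride, with no other nucleophilic site in the molecule.

**Compound list**

1 | 2-iodothiophene | Ic1cccs1 | starting material
2 | tert-butyl(but-3-yn-1-yloxy)dimethylsilane | C#CCCO[Si](C)(C)C(C)(C)C | starting material
3 | tert-butyldimethyl{[4-(thiophen-2-yl)but-3-yn-1-yl]oxy}silane | CC(C)(C)[Si](C)(C)OCCC#Cc1cccs1 | intermediate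
4 | 2-chloro-N-methoxy-N-methylacetamide | CON(C)C(=O)CCl | starting material
5 | {5-[4-(tert-butyldimethylsilyloxy)but-1-yn-1-yl]thiophen-2-yl}lithium | [Li]c1ccc(C#CCCO[Si](C)(C)C(C)(C)C)s1 | intermediate
6 | lithium 2-chloro-1-[methoxy(methyl)amino]-1-{5-[4-(tert-butyldimethylsilyloxy)but-1-yn-1-yl]thiophen-2-yl}ethan-1-olate (racemic) | [Li]OC(CCl)(N(C)OC)c1ccc(C#CCCO[Si](C)(C)C(C)(C)C)s1 | intermediate
7 | 2-chloro-1-{5-[4-(tert-butyldimethylsilyloxy)but-1-yn-1-yl]thiophen-2-yl}ethan-1-one | O=C(CCl)c1ccc(C#CCCO[Si](C)(C)C(C)(C)C)s1 | intermediate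
8 | S-(2-{5-[4-(tert-butyldimethylsilyloxy)but-1-yn-1-yl]thiophen-2-yl}-2-oxoethyl) ethanethioate | CC(=O)SCC(=O)c1ccc(C#CCCO[Si](C)(C)C(C)(C)C)s1 | intermediate
9 | 1,3-dichloroacetone | ClCC(=O)CCl | starting material
10 | isovaleric acid (3-methylbutanoic acid) | CC(C)CC(=O)O | starting material
11 | potassium 3-methylbutanoate | CC(C)CC(=O)[O-].[K+] | intermediate
12 | 3-chloro-2-oxopropyl 3-methylbutanoate | CC(C)CC(=O)OCC(=O)CCl | intermediate
13 | sodium 2-{5-[4-(tert-butyldimethylsilyloxy)but-1-yn-1-yl]thiophen-2-yl}-2-oxoethane-1-thiolate | [Na+].[S-]CC(=O)c1ccc(C#CCCO[Si](C)(C)C(C)(C)C)s1 | intermediate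
14 | 3-[(2-{5-[4-(tert-butyldimethylsilyloxy)but-1-yn-1-yl]thiophen-2-yl}-2-oxoethyl)sulfanyl]-2-oxopropyl 3-methylbutanoate | CC(C)CC(=O)OCC(=O)CSCC(=O)c1ccc(C#CCCO[Si](C)(C)C(C)(C)C)s1 | intermediate
15 | (6-{5-[4-(tert-butyldimethylsilyloxy)but-1-yn-1-yl]thiophen-2-yl}-1,4-dithiin-2-yl)methyl 3-methylbutanoate | CC(C)CC(=O)OCC1=CSC=C(c2ccc(C#CCCO[Si](C)(C)C(C)(C)C)s2)S1 | intermediate
16 | (6-{5-[4-(tert-butyldimethylsilyloxy)but-1-yn-1-yl]thiophen-2-yl}-1,4-dithiin-2-yl)methyl 3-methylbutanoate 4-oxide (racemic at sulfur) | O=S1C=C(c2ccc(C#CCCO[Si](C)(C)C(C)(C)C)s2)SC(COC(=O)CC(C)C)=C1 | intermediate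
17 | cis-fused 3,6-dithiabicyclo[3.1.0]hexane 6-oxide carrying the thiocarbonyl ylide C2–S3–C4 (C2 thienyl, C4 isovaleroyloxymethyl), transient | O=S1C2C1[C-](COC(=O)CC(C)C)[S+]=C2c1ccc(C#CCCO[Si](C)(C)C(C)(C)C)s1 | intermediate
18 | {5'-[4-(tert-butyldimethylsilyloxy)but-1-yn-1-yl]-2,2'-bithiophen-5-yl}methyl 3-methylbutanoate | CC(C)CC(=O)OCc1ccc(-c2ccc(C#CCCO[Si](C)(C)C(C)(C)C)s2)s1 | intermediate
19 | [5'-(4-hydroxybut-1-yn-1-yl)-2,2'-bithiophen-5-yl]methyl 3-methylbutanoate | CC(C)CC(=O)OCc1ccc(-c2ccc(C#CCCO)s2)s1 | intermediate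
20 | 3-methylbutanoyl chloride | CC(C)CC(Cl)=O | starting material
21 | 4-{5'-[(3-methylbutanoyloxy)methyl]-2,2'-bithiophen-5-yl}but-3-yn-1-yl 3-methylbutanoate | CC(C)CC(=O)OCCC#Cc1ccc(-c2ccc(COC(=O)CC(C)C)s2)s1 | target

**Step count**

Total steps: 10. Longest linear sequence: 9 (steps 1, 2, 3, 5, 6, 7, 8, 9, 10); step 4 is the side branch.

**Steps most likely to fail**

Step 7. Oxygen may be delivered to the hindered sulfur S1 instead of S4, or a second oxidation may follow the first, so that the wrong sulfur, or none, is set up to leave. The fallback sets out from 14 and fixes the oxidised sulfur while the molecule has only one. mCPBA (2.2 equiv, CH2Cl2, 0 °C) should convert 14 into the sulfone 3-[(2-{5-[4-(tert-butyldimethylsilyloxy)but-1-yn-1-yl]thiophen-2-yl}-2-oxoethyl)sulfonyl]-2-oxopropyl 3-methylbutanoate F1. Lawesson's reagent, which leaves sulfones untouched, in toluene at 80–100 °C should close it to (6-{5-[4-(tert-butyldimethylsilyloxy)but-1-yn-1-yl]thiophen-2-yl}-1,4-dithiin-2-yl)methyl 3-methylbutanoate 4,4-dioxide F2. Heating F2 in o-dichlorobenzene at 160–180 °C should then expel SO2 by the same electrocyclization and cheletropic sequence, and the route is rejoined at 18.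

Step 8. The sulfoxide may lose only oxygen and revert to 15, or the electron-rich material may decompose before the ring contracts. The fallback sets out from 3 and forms the bond between ring A and ring B by cross-coupling. Lithiation as in step 2 and quenching with Bu3SnCl should give tributyl{5-[4-(tert-butyldimethylsilyloxy)but-1-yn-1-yl]thiophen-2-yl}stannane F3. Purchased (5-bromothiophen-2-yl)methanol (OCc1ccc(Br)s1) is acylated with 20 (Et3N, DMAP, CH2Cl2) to (5-bromothiophen-2-yl)methyl 3-methylbutanoate F4. Stille coupling of F3 and F4 (Pd(PPh3)4, toluene, 100 °C) returns to the route at 18.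

Step 6. Thionation may stop at open-chain thiocarbonyl compounds, an aldol-type five-membered closure of the acidic SCH2 group may compete, or the silyl ether may be lost to the acidic phosphorus by-products. The fallback sets out from 2 and 20 and attaches the alkyne last to a purchased bithiophene. 5'-Bromo-2,2'-bithiophene-5-carbaldehyde (O=Cc1ccc(-c2ccc(Br)s2)s1) is reduced with NaBH4 in MeOH/THF at 0 °C to (5'-bromo-2,2'-bithiophen-5-yl)methanol F5. Acylation with 20 (Et3N, DMAP, CH2Cl2) gives (5'-bromo-2,2'-bithiophen-5-yl)methyl 3-methylbutanoate F6. Sonogashira coupling of F6 with 2 (Pd(PPh3)2Cl2, CuI, Et3N, THF, 50 °C) rejoins the route at 18.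

**Further compounds**

F1 | step 7 | 3-[(2-{5-[4-(tert-butyldimethylsilyloxy)but-1-yn-1-yl]thiophen-2-yl}-2-oxoethyl)sulfonyl]-2-oxopropyl 3-methylbutanoate | CC(C)CC(=O)OCC(=O)CS(=O)(=O)CC(=O)c1ccc(C#CCCO[Si](C)(C)C(C)(C)C)s1
F2 | step 7 | (6-{5-[4-(tert-butyldimethylsilyloxy)but-1-yn-1-yl]thiophen-2-yl}-1,4-dithiin-2-yl)methyl 3-methylbutanoate 4,4-dioxide | O=S1(=O)C=C(c2ccc(C#CCCO[Si](C)(C)C(C)(C)C)s2)SC(COC(=O)CC(C)C)=C1
F3 | step 8 | tributyl{5-[4-(tert-butyldimethylsilyloxy)but-1-yn-1-yl]thiophen-2-yl}stannane | CCCC[Sn](CCCC)(CCCC)c1ccc(C#CCCO[Si](C)(C)C(C)(C)C)s1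
F4 | step 8 | (5-bromothiophen-2-yl)methyl 3-methylbutanoate | CC(C)CC(=O)OCc1ccc(Br)s1
F5 | step 6 | (5'-bromo-2,2'-bithiophen-5-yl)methanol | OCc1ccc(-c2ccc(Br)s2)s1
F6 | step 6 | (5'-bromo-2,2'-bithiophen-5-yl)methyl 3-methylbutanoate | CC(C)CC(=O)OCc1ccc(-c2ccc(Br)s2)s1
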